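**Retrosynthetic overview**
- Feature: ring A (C4a, C5, C6, C7, C8, C8a) is hexasubstituted. Its C5(O)–C6(CH2)–C7(O)–C8(prenyl) half is the carbon chain of a 1-alkoxy-3-siloxy-1,3-diene whose C5=C6 bond lies inside dihydropyran ring E.
- After a final desilylation, C5–C4a and C8–C8a are cut by a retro-(4+2)/rearomatization. This gives a 4a-bromo-4-pyranone holding rings B, C, D and F, and a (Z)-silyl dienol ether holding ring E and the prenyl group.
- Bromopyranone: ring B comes from C3-acylation of the ring D coumaranone with 2,3-dibromoacryloyl chloride and O1–C8a closure. Bromine arrives with the three-carbon unit, so electron-rich ring D never meets a brominating agent. Ring C comes from a chromanquinone and a silyl ketene acetal, ring F from propargyl Claisen chemistry on 2,5-dimethoxyphenol.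
- Diene: ring E from acrolein and isobutene, C7 by trichloroacetylation, C8 and prenyl by a Weinreb ketone synthesis, then Z-selective enol silylation.
- Ring order: F, C, B (D present from the start); E separately; A last.

Key step: step 15

Remark: chromone numbering is used (O1, C2, C3, C4, C4a, C5–C8, C8a; ring D C1'–C6'; furan oxygen O2'). Ring B is the pyranone, ring C the furan, ring E the dihydropyran on C5/C6, ring F the dihydropyran on C3'/C4'. The target has no stereocentre, so the only stereochemical element that matters is the Z geometry of the silyl dienol ether.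

**Step 1**
Reactants: 1 2,5-dimethoxyphenol; 2 3-chloro-3-methylbut-1-yne
Product: 3 1,4-dimethoxy-2-[(2-methylbut-3-yn-2-yl)oxy]benzene
Conditions: DBU, CuCl2·2H2O (1 mol %), MeCN, 0 °C → rt
Reagents that add atoms: none
Why: Copper-catalysed O-alkylation of a phenol with a tertiary propargylic chloride is the standard route to aryl 1,1-dimethylpropargyl ethers, and the single phenolic OH of 1 is the only nucleophile.

**Step 2**
Reactants: 3 aryl propargyl ether
Product: 4 5,8-dimethoxy-2,2-dimethyl-2H-chromene
Conditions: o-xylene, 140 °C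
Reagents that add atoms: none
Why: Aromatic propargyl Claisen rearrangement, 1,5-hydrogen shift and oxa-6π electrocyclization close ring F as a chromene, and the carbon can migrate only to the one free ortho position because the other carries OMe.

**Step 3**
Reactants: 4 chromene
Product: 5 5,8-dimethoxy-2,2-dimethylchroman
Conditions: H2 (1 atm), Pd/C, EtOAc, rt
Reagents that add atoms: none
Why: Catalytic hydrogenation saturates the styrene-type C=C of the chromene while the aryl ethers and the arene are untouched.

**Step 4**
Reactants: 5 dimethoxychroman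
Product: 6 2,2-dimethylchroman-5,8-dione (chromanquinone)
Conditions: (NH4)2Ce(NO3)6 (2.5 equiv), MeCN/H2O, 0 °C
Reagents that add atoms: water, O
Why: Oxidative demethylation of a para-dimethoxyarene by (NH4)2Ce(NO3)6 gives the para-quinone, and the chroman oxygen stays as a vinylogous ester oxygen because it has no para oxygen partner.

**Step 5**
Reactants: 6 chromanquinone; 7 1-(tert-butyldimethylsilyloxy)-1-methoxyethene
Product: 9 5'-O-TBS ring D coumaranone, via hydroquinone mono-TBS ether ester 8 (not isolated)
Conditions: 7 (1.2 equiv), Sc(OTf)3 (5 mol %), CH2Cl2, −78 → 0 °C; solvent change, p-TsOH·H2O (10 mol %), PhMe, 80 °C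
Reagents that add atoms: none
Why: Mukaiyama–Michael addition in which the ring oxygen donates into the C5 carbonyl (chroman numbering), so that the C8 carbonyl, chelated together with that oxygen, is the acceptor and its β-carbon C6 (future C1') is attacked; the silyl group moves to O8 (future O5'), which also blocks redox exchange with unreacted quinone, and the free 5-OH next to the new side chain lactonizes under acid to close ring C.

**Step 6**
Reactants: 10 propiolic acid
Product: 11 (E)-2,3-dibromoprop-2-enoic acid
Conditions: Br2 (1.0 equiv), CHCl3, 0 °C → rt, dark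
Reagents that add atoms: bromine, BrBr
Why: Electrophilic anti addition of bromine to the alkyne gives the E-dibromoalkene, and the electron-poor product does not take up a second equivalent under these conditions.

**Step 7**
Reactants: 11 dibromoacrylic acid
Product: 12 (E)-2,3-dibromoprop-2-enoyl chloride
Conditions: (COCl)2, DMF (cat.), CH2Cl2, rt
Reagents that add atoms: oxalyl chloride, O=C(Cl)C(=O)Cl
Why: Standard acid chloride formation through the catalytic Vilsmeier-type chloroiminium species, with no α-hydrogen available for ketene formation.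

**Step 8**
Reactants: 9 coumaranone; 12 dibromoacryloyl chloride
Product: 14 4a-bromo benzofuro-fused pyran-4-one carrying ring D, via 3-(2,3-dibromoacryloyl) enol 13 (not isolated)
Conditions: NaH (2.2 equiv), THF, 0 °C, Ar; 12, DMAP (10 mol %), 0 °C → rt, then 50 °C
Reagents that add atoms: none
Why: Claisen-type C-acylation of the benzofuranone enolate (O-acylated material is returned by DMAP-mediated O-to-C acyl transfer) gives the stabilized enolate of 13, whose lactone-derived oxygen displaces the β-bromide by intramolecular addition–elimination; this is the acylation/O-cyclization sequence that turns malonates and β-keto esters into 2-alkoxy- and 2-alkylchromones with 2-halobenzoyl chlorides, and it places bromine at C4a without electrophilic bromination of ring D.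

**Step 9**
Reactants: 15 acrolein; 16 isobutene
Product: 17 2,2-dimethyl-3,4-dihydro-2H-pyran
Conditions: 16 (3 equiv), hydroquinone (cat.), steel autoclave, 190 °C
Reagents that add atoms: none
Why: Thermal inverse-electron-demand hetero-Diels–Alder reaction of acrolein as the oxadiene, known for 1,1-disubstituted alkenes, in which the nucleophilic CH2 terminus of isobutene bonds to the acrolein β-carbon and the tertiary carbon bonds to oxygen.

**Step 10**
Reactants: 17 dihydropyran; 18 trichloroacetyl chloride
Product: 19 2,2,2-trichloro-1-(6,6-dimethyl-5,6-dihydro-4H-pyran-3-yl)ethanone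
Conditions: pyridine, CH2Cl2, 0 °C → rt
Reagents that add atoms: none
Why: Enol ethers are acylated at their β-carbon by trichloroacetyl chloride without a Lewis acid (addition, then pyridine-assisted loss of HCl), whereas direct acylation with an unactivated alkenoyl chloride would need a Lewis acid that neither the tertiary enol ether nor a trisubstituted alkene tolerates.

**Step 11**
Reactants: 19 trichloromethyl ketone
Product: 20 methyl 6,6-dimethyl-5,6-dihydro-4H-pyran-3-carboxylate
Conditions: MeOH, K2CO3 (cat.), 0 °C → rt
Reagents that add atoms: methanol, CO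
Why: Haloform-type cleavage in which methoxide adds to the strongly activated ketone and expels the trichloromethyl anion, leaving the vinylogous carbonate ester.

**Step 12**
Reactants: 20 methyl ester
Product: 21 N-methoxy-N,6,6-trimethyl-5,6-dihydro-4H-pyran-3-carboxamide
Conditions: MeNH(OMe)·HCl (1.5 equiv), i-PrMgCl (3.0 equiv), THF, −20 → 0 °C
Reagents that add atoms: N,O-dimethylhydroxylamine hydrochloride, CNOC.Cl
Why: Aminolysis of the ester by the magnesium amide of N,O-dimethylhydroxylamine is the usual direct ester-to-Weinreb-amide conversion and leaves the enol ether alone.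

**Step 13**
Reactants: 21 Weinreb amide; 22 5-bromo-2-methylpent-2-ene
Product: 24 1-(6,6-dimethyl-5,6-dihydro-4H-pyran-3-yl)-5-methylhex-4-en-1-one, via homoprenylmagnesium bromide 23 (not isolated)
Conditions: 22, Mg, THF, 40 °C; then 21, THF, 0 °C; aq. NH4Cl
Reagents that add atoms: magnesium, [Mg] (held only in 23)
Why: Weinreb ketone synthesis in which the chelated tetrahedral adduct holds until work-up, so that one homoprenyl group is introduced by 1,2-addition.

**Step 14**
Reactants: 24 ketone
Product: 25 (Z)-silyl dienol ether of 24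
Conditions: TBSOTf (1.2 equiv), Et3N (2 equiv), Et2O, 0 °C; pentane extraction
Reagents that add atoms: tert-butyldimethylsilyl triflate, CC(C)(C)[Si](C)(C)OS(=O)(=O)C(F)(F)F
Why: Soft enolization and O-silylation at the only enolizable position (future C8), the method used for acyclic 1-methoxy-2-methyl-3-siloxypenta-1,3-dienes, should give the Z enol ether because allylic strain keeps the chain away from the dihydropyranyl group, which puts the prenyl group on the outside of the s-cis diene.

**Step 15**
Reactants: 14 bromopyranone; 25 silyl dienol ether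
Product: 28 7,5'-bis-O-TBS ether of the target, via bromo cycloadduct 26 (not isolated), via bromocyclohexadiene 27 (not isolated)
Conditions: 25 (1.3 equiv), 2,4,6-collidine (2 equiv), BHT (cat.), PhMe, sealed tube, 120 °C, Ar; cool to 0 °C, DDQ (1.5 equiv); then DBU (5 equiv), 0 °C → rt
Reagents that add atoms: none
Why: Proposed new method: the doubly donor-substituted diene 25 carries its largest HOMO coefficient at C8 and the α-bromo enone of 14 its largest LUMO coefficient at the β-carbon C8a, so a normal-demand, probably asynchronous (4+2) cycloaddition should bond C8 to C8a and C5 to C4a and close ring A suprafacially as a six-membered ring, while the tetrasubstituted C2=C3 bond locked in the benzofuran and the unactivated prenyl alkene cannot compete. The closest known reaction type is the Diels–Alder reaction of 3-formyl-, 3-acyl-, 3-cyano- or 3-nitrochromones with 1-alkoxy-3-siloxybutadienes followed by aromatization to xanthones; a 3-bromo-4-pyranone fused to a benzofuran, and retention of the 1-alkoxy oxygen, are new. The four sp3 centres of 26 (cis C4a/C8a fusion from the suprafacial addition, C5 and C8 from the endo or exo approach) need no control because all of them become sp2. What must be controlled is the mode of aromatization: if a strong base acted first, loss of HBr would leave an enone whose vinylogously acidic C8 hydrogen is removed with expulsion of the C5 alkoxide (or of O1), so only collidine is present during heating and DDQ acts first, taking the hydride at C5 (α to oxygen and allylic to the silyl enol ether) with loss of the C8 proton to give 27, in which C5 and C8 are already sp2 and keep their substituents. In 27 the only elimination left is that of the C8a hydrogen and the C4a bromide, which DBU brings about with the gain of aromaticity. Should the 7-O-silyl group be lost to DDQ in part, the 7-phenol formed is carried into step 16 all the same.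

**Step 16**
Reactants: 28 bis-TBS ether
Product: 29 target CNP0081329.0
Conditions: n-Bu4NF (2.5 equiv), AcOH (2.5 equiv), THF, 0 °C → rt
Reagents that add atoms: none
Why: Fluoride-induced cleavage of both aryl silyl ethers, buffered with AcOH so that the phenoxides do not attack the electrophilic C2 of the pyranone, should release the achiral target.

**Compound list**
1 | 2,5-dimethoxyphenol | COc1ccc(OC)c(O)c1 | starting material
2 | 3-chloro-3-methylbut-1-yne | C#CC(C)(C)Cl | starting material
3 | 1,4-dimethoxy-2-[(2-methylbut-3-yn-2-yl)oxy]benzene | COc1ccc(OC)c(OC(C)(C)C#C)c1 | intermediate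
4 | 5,8-dimethoxy-2,2-dimethyl-2H-chromene | COc1ccc(OC)c2OC(C)(C)C=Cc12 | intermediate
5 | 5,8-dimethoxy-2,2-dimethylchroman | COc1ccc(OC)c2OC(C)(C)CCc12 | intermediate
6 | 2,2-dimethylchroman-5,8-dione | O=C1C=CC(=O)C2=C1OC(C)(C)CC2 | intermediate
7 | 1-(tert-butyldimethylsilyloxy)-1-methoxyethene | C=C(OC)O[Si](C)(C)C(C)(C)C | starting material
8 | methyl 2-[8-(tert-butyldimethylsilyloxy)-5-hydroxy-2,2-dimethylchroman-6-yl]acetate (not isolated) | COC(=O)Cc1cc(O[Si](C)(C)C(C)(C)C)c2OC(C)(C)CCc2c1O | intermediate
9 | ring D coumaranone: benzofuran-2(3H)-one with OTBS at C5 and a 2,2-dimethyldihydropyran fused at C6 (through O) and C7 (through CH2) | O=C1Cc2cc(O[Si](C)(C)C(C)(C)C)c3OC(C)(C)CCc3c2O1 | intermediate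
10 | propiolic acid | C#CC(=O)O | starting material
11 | (E)-2,3-dibromoprop-2-enoic acid | Br/C=C(/Br)C(=O)O | intermediate
12 | (E)-2,3-dibromoprop-2-enoyl chloride | Br/C=C(/Br)C(=O)Cl | intermediate
13 | 3-[(E)-2,3-dibromoacryloyl] derivative of 9, drawn as the 2-hydroxybenzofuran enol (sodium enolate in the flask, not isolated) | Br/C=C(/Br)C(=O)c1c(O)oc2c1cc(O[Si](C)(C)C(C)(C)C)c1OC(C)(C)CCc21 | intermediate
14 | 4a-bromo-4H-pyrano[2,3-b]benzofuran-4-one carrying ring D (5'-OTBS) and ring F; Br at C4a, H at C8a | O=c1c(Br)coc2oc3c4CCC(C)(C)Oc4c(O[Si](C)(C)C(C)(C)C)cc3c12 | intermediate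
15 | acrolein | C=CC=O | starting material
16 | isobutene | CC(C)=C | starting material
17 | 2,2-dimethyl-3,4-dihydro-2H-pyran | CC1(C)CCC=CO1 | intermediate
18 | trichloroacetyl chloride | ClC(=O)C(Cl)(Cl)Cl | starting material
19 | 2,2,2-trichloro-1-(6,6-dimethyl-5,6-dihydro-4H-pyran-3-yl)ethanone | O=C(C1=COC(C)(C)CC1)C(Cl)(Cl)Cl | intermediate
20 | methyl 6,6-dimethyl-5,6-dihydro-4H-pyran-3-carboxylate | COC(=O)C1=COC(C)(C)CC1 | intermediate
21 | N-methoxy-N,6,6-trimethyl-5,6-dihydro-4H-pyran-3-carboxamide | CON(C)C(=O)C1=COC(C)(C)CC1 | intermediate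
22 | 5-bromo-2-methylpent-2-ene | CC(C)=CCCBr | starting material
23 | (4-methylpent-3-en-1-yl)magnesium bromide (not isolated) | CC(C)=CCC[Mg]Br | intermediate
24 | 1-(6,6-dimethyl-5,6-dihydro-4H-pyran-3-yl)-5-methylhex-4-en-1-one | CC(C)=CCCC(=O)C1=COC(C)(C)CC1 | intermediate
25 | (Z)-tert-butyldimethylsilyl dienol ether of 24 | CC(C)=CC/C=C(\O[Si](C)(C)C(C)(C)C)C1=COC(C)(C)CC1 | intermediate
26 | bromo cycloadduct, racemic, endo isomer drawn (the exo isomer may accompany it): sp3 C4a(Br), C8a(H), C5(H), C8(H), C6=C7(OTBS) (not isolated) | CC(C)=CC[C@@H]1C(O[Si](C)(C)C(C)(C)C)=C2CCC(C)(C)O[C@@H]2[C@]2(Br)C(=O)c3c(O[C@H]12)oc1c4CCC(C)(C)Oc4c(O[Si](C)(C)C(C)(C)C)cc13 | intermediate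
27 | bromocyclohexadiene, racemic, 4a-Br and 8a-H cis: C5=C6 and C7=C8 in ring A (not isolated) | CC(C)=CCC1=C(O[Si](C)(C)C(C)(C)C)C2=C(OC(C)(C)CC2)[C@]2(Br)C(=O)c3c(O[C@H]12)oc1c4CCC(C)(C)Oc4c(O[Si](C)(C)C(C)(C)C)cc13 | intermediate
28 | 7,5'-bis-O-TBS ether of the target | CC(C)=CCc1c(O[Si](C)(C)C(C)(C)C)c2CCC(C)(C)Oc2c2c(=O)c3c(oc12)oc1c4CCC(C)(C)Oc4c(O[Si](C)(C)C(C)(C)C)cc13 | intermediate
29 | CNP0081329.0 | CC(C)=CCc1c(O)c2c(c3c(=O)c4c(oc13)oc1c3c(c(O)cc14)OC(C)(C)CC3)OC(C)(C)CC2 | target

**Step count**
Total step count: 16.
Longest linear sequence: 8 steps (steps 1–5, 8, 15, 16). The branch from acrolein (steps 9–14, 15, 16) is equally long.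

**Steps most likely to fail**

**1. Step 15.**
- What may go wrong: the push–pull C4a=C8a bond may be too weak a dienophile, so that the diene degrades thermally before it adds. Aromatization may also run with expulsion of the C5 alkoxide instead of dehydrogenation.
- Fallback: known isoflavone chemistry. Ring A is taken from a phloroglucinol, C3–C1' is made by Suzuki–Miyaura coupling, and O2'–C2 by DDQ cyclodehydrogenation of a 2'-hydroxyisoflavone. It sets out from 6 and comes back at 28.
- Ring D partner: HBr (33% in AcOH, CH2Cl2, 0 °C) adds to 6 at C6 to give 6-bromo-2,2-dimethylchroman-5,8-diol F1. TBSCl/imidazole silylates the less hindered 8-OH to give 6-bromo-8-(tert-butyldimethylsilyloxy)-2,2-dimethylchroman-5-ol F2. Miyaura borylation (B2pin2, PdCl2(dppf), KOAc, dioxane, 90 °C) gives the pinacol boronate F3.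
- Ring A/B partner: 2,4,6-trihydroxyacetophenone and isoprene (Amberlyst 15, THF/heptane, 65 °C) give, after separation from the 6-acetyl isomer, 1-(5,7-dihydroxy-2,2-dimethylchroman-8-yl)ethanone F4. C-prenylation at the only free ring carbon (prenyl bromide, aq. KOH, 0 °C) gives the 6-prenyl ketone F5. TBSOTf/2,6-lutidine (−78 °C) silylates the non-chelated hydroxyl to give the 5-O-TBS ketone F6. DMF dimethyl acetal (PhMe, 90 °C) gives the (E)-enaminone F7, and I2 (CHCl3, rt) cyclizes it to the 3-iodochromone F8.
- Union: coupling of F8 with F3 (Pd(PPh3)4, K3PO4, dioxane, 80 °C) gives the 2'-hydroxyisoflavone F9. DDQ (dioxane, rt → 60 °C) closes furan ring C to 28.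
- Price: a regioisomer separation on the phloroglucinol ring.

**2. Step 8.**
- What may go wrong: persistent O-acylation, attack of the enolate carbon on the β-bromo carbon of the acid chloride, or sluggish O1–C8a closure of the stabilized enolate.
- Fallback: the halogenative enaminone closure used for 3-halochromones. It sets out from 9 and comes back at 14.
- Ac2O, Et3N and DMAP (CH2Cl2, rt) give, after O-to-C acyl transfer, the 3-acetyl coumaranone enol F10. DMF dimethyl acetal (PhMe, 80 °C) gives the (E)-enaminone F11.
- Br2 (1 equiv, CHCl3, 0 °C) brominates the strongly nucleophilic enaminone α-carbon. The enol oxygen then closes on the iminium carbon, and loss of dimethylamine gives 14.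

**3. Step 5.**
- What may go wrong: attack at C7 instead of C6 of the quinone, electron transfer and redox exchange between adduct and quinone, or loss of the silyl group before lactonization.
- Fallback: the C–C bond is made by cross-coupling on the arene and the oxidation state is adjusted afterwards. It sets out from 5 and comes back at 9.
- NBS (MeCN, 0 °C) brominates 5 para to the ring oxygen and ortho to the 5-OMe group to give 6-bromo-5,8-dimethoxy-2,2-dimethylchroman F12. Palladium-catalysed coupling with the Reformatsky reagent BrZnCH2CO2t-Bu (Pd(dba)2, P(t-Bu)3, THF, rt) gives the tert-butyl arylacetate F13.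
- (NH4)2Ce(NO3)6 (MeCN/H2O, 0 °C) gives the quinone acetate F14, and Na2S2O4 (EtOAc/H2O) gives the hydroquinone ester F15.
- p-TsOH (PhMe, 80 °C) cleaves the tert-butyl ester and lactonizes to the 5-hydroxy coumaranone F16. TBSCl/imidazole (DMF) then gives 9.

**Further compounds**
F1 | step 15 | 6-bromo-2,2-dimethylchroman-5,8-diol | Oc1cc(Br)c(O)c2CCC(C)(C)Oc12
F2 | step 15 | 6-bromo-8-(tert-butyldimethylsilyloxy)-2,2-dimethylchroman-5-ol | CC(C)(C)[Si](C)(C)Oc1cc(Br)c(O)c2CCC(C)(C)Oc12
F3 | step 15 | 8-(tert-butyldimethylsilyloxy)-2,2-dimethyl-6-(4,4,5,5-tetramethyl-1,3,2-dioxaborolan-2-yl)chroman-5-ol | CC(C)(C)[Si](C)(C)Oc1cc(B3OC(C)(C)C(C)(C)O3)c(O)c2CCC(C)(C)Oc12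
F4 | step 15 | 1-(5,7-dihydroxy-2,2-dimethylchroman-8-yl)ethanone | CC(=O)c1c(O)cc(O)c2CCC(C)(C)Oc12
F5 | step 15 | 1-[5,7-dihydroxy-2,2-dimethyl-6-(3-methylbut-2-enyl)chroman-8-yl]ethanone | CC(=O)c1c(O)c(CC=C(C)C)c(O)c2CCC(C)(C)Oc12
F6 | step 15 | 1-[5-(tert-butyldimethylsilyloxy)-7-hydroxy-2,2-dimethyl-6-(3-methylbut-2-enyl)chroman-8-yl]ethanone | CC(=O)c1c(O)c(CC=C(C)C)c(O[Si](C)(C)C(C)(C)C)c2CCC(C)(C)Oc12
F7 | step 15 | (E)-3-(dimethylamino)prop-2-en-1-one (enaminone) of F6 | CN(C)/C=C/C(=O)c1c(O)c(CC=C(C)C)c(O[Si](C)(C)C(C)(C)C)c2CCC(C)(C)Oc12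
F8 | step 15 | 3-iodochromone with 7-OTBS, 8-prenyl and ring E on C5/C6 | O=c1c(I)coc2c(CC=C(C)C)c(O[Si](C)(C)C(C)(C)C)c3CCC(C)(C)Oc3c12
F9 | step 15 | 2'-hydroxyisoflavone, 7,5'-bis-O-TBS, with rings E and F | O=c1c(-c2cc(O[Si](C)(C)C(C)(C)C)c3OC(C)(C)CCc3c2O)coc2c(CC=C(C)C)c(O[Si](C)(C)C(C)(C)C)c3CCC(C)(C)Oc3c12
F10 | step 8 | 3-acetyl derivative of 9, drawn as the 2-hydroxybenzofuran enol | CC(=O)c1c(O)oc2c1cc(O[Si](C)(C)C(C)(C)C)c1OC(C)(C)CCc21
F11 | step 8 | (E)-3-(dimethylamino)acryloyl derivative of 9, enol form | CN(C)/C=C/C(=O)c1c(O)oc2c1cc(O[Si](C)(C)C(C)(C)C)c1OC(C)(C)CCc21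
F12 | step 5 | 6-bromo-5,8-dimethoxy-2,2-dimethylchroman | COc1cc(Br)c(OC)c2CCC(C)(C)Oc12
F13 | step 5 | tert-butyl 2-(5,8-dimethoxy-2,2-dimethylchroman-6-yl)acetate | COc1cc(CC(=O)OC(C)(C)C)c(OC)c2CCC(C)(C)Oc12
F14 | step 5 | tert-butyl 2-(2,2-dimethyl-5,8-dioxochroman-6-yl)acetate | O=C1C=C(CC(=O)OC(C)(C)C)C(=O)C2=C1OC(C)(C)CC2
F15 | step 5 | tert-butyl 2-(5,8-dihydroxy-2,2-dimethylchroman-6-yl)acetate | CC(C)(C)OC(=O)Cc1cc(O)c2OC(C)(C)CCc2c1O
F16 | step 5 | 5-hydroxy ring D coumaranone (9 without TBS) | O=C1Cc2cc(O)c3OC(C)(C)CCc3c2O1
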